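The Thursday flask was charged with 0.0500 M of starting material and held 0.0373 M of target at 20 min. I wanted to know what such an amount becomes with less catalyst.

| flask | starting material | coupling partner | free catalyst | target | time |
|---|---|---|---|---|---|
| Thursday's | 0.0500 M | 0.125 M | 0.00150 M |  |  |
| Friday's | 0.0300 M | 0.105 M | 0.00150 M |  |  |
| Sunday's | 0.0500 M | 0.125 M | 0.00150 M | 0.0250 M |  |
| Wednesday's | 0.0500 M | 0.125 M | 7.50 × 10⁻⁴ M |  |  |
| Saturday's | 0.0500 M | 0.125 M | 4.30 × 10⁻⁴ M |  | 20 min |

- Thursday's run (time / min: [target] / M): 0.80: 0.0101; 1.3: 0.0148; 2.0: 0.0188; 3.2: 0.0231; 5.0: 0.0273; 8.0: 0.0316; 13: 0.0345; 20: 0.0373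
- Friday's run (time / min: [target] / M): 0.80: 0.0058; 1.3: 0.0080; 2.0: 0.0102; 3.2: 0.0131; 5.0: 0.0156; 8.0: 0.0186; 13: 0.0206; 20: 0.0218
- Sunday's run (time / min: [target] / M): 0.80: 0.0357; 1.3: 0.0396; 2.0: 0.0439; 3.2: 0.0485; 5.0: 0.0528; 8.0: 0.0562; 13: 0.0596; 20: 0.0619
- Wednesday's run (time / min: [target] / M): 0.80: 0.0061; 1.3: 0.0082; 2.0: 0.0104; 3.2: 0.0142; 5.0: 0.0173; 8.0: 0.0197; 13: 0.0226; 20: 0.0248

(readings scatter by 3 × 10⁻⁴ M)

- the power of [free catalyst] that the first rate follows, about the charge of the Thursday's run; measure it at two percent of starting material made into target
- the Friday's run starts with 0.0200 M less of starting material and of coupling partner than the Thursday's run, and with no target. Compared where both hold the same amount of starting material, once fifteen percent of what the Friday's run was charged with has turned into target, is the Friday's run faster, slower or alike (within a tenth)?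
- target in the Saturday's run at 20 min, as a share of the starting material charged

- Overall: starting material + coupling partner -> target, with free catalyst as catalyst.
- Constant volume, constant temperature.
- An order is taken over about fifteen percent of the charge, up and down.

A first-order loss runs straight in a logarithm, so with S the starting material charged, P the target made and C the catalyst charged, I counted progress as L = ln(S/(S − P)). Dividing by C gave W = L/C at 20 min, the exposure per catalyst:

W = 1.37 / 0.00150 M = 914 L mol⁻¹

I then set up two extreme versions of the Saturday flask from Thursday's readings. In the first, free catalyst keeps its first pace of L, and the share made is high: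

pace = 0.282 min⁻¹, share = 80.2 %

In the second, each catalyst makes a fixed amount of target, and the share is low:

target per catalyst = 24.9, share = 21.4 %

Both failed on the readings. Thursday's first pace gives L = 5.64 at 20 min, more than the 1.37 read. Wednesday, with half of Thursday's catalyst, held 0.0248 M of target, more than the 0.0186 M of the fixed-amount version. W passed the same test: it gives Wednesday L = 0.685, and the reading gives 0.685. So I carried W over to Saturday:

L = W × 4.30 × 10⁻⁴ M = 0.393, share = 32.5 %

The forecast gave 0.95, faster and 33 %, on this ground: “It follows time rather than turnover, so the catalyst is dying.”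

The flask gave a power of free catalyst of 1.0, a Friday flask faster than Thursday's where both held the same amount of starting material, by a rate ratio of 2.2, and 34.2 % of the starting material charged as target at 20 min in the Saturday flask, whose W was 973 L mol⁻¹.

    free catalyst + starting material + coupling partner → target + free catalyst (1908 L² mol⁻² min⁻¹)
    2 coupling partner → lost reagent (1.140 L mol⁻¹ min⁻¹)
    free catalyst + coupling partner → spent catalyst + coupling partner (1.122 L mol⁻¹ min⁻¹)

Saturday's target was held down by coupling partner going to lost reagent together with free catalyst going to spent catalyst. The forecast's 33 % would have been wrong for a Saturday flask without the path to lost reagent, which gave 48.6 %, more than the forecast. There W came to 1550 L mol⁻¹.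

All runs are simulated from invented constants, noise included.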